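The constant with which partner takes the substrate is larger than the one with which second reagent takes it, and the recipes differ in how second reagent or substrate goes in.

| flask | substrate | partner | second reagent | third reagent | capture agent | time | remark |
|---|---|---|---|---|---|---|---|
| south-west | 0.0020 M | 1.20 equiv | 3.00 equiv (in portions, 3, over 15 s) | 2.50 equiv | 0.600 mM | 40 s | first portion at the start, last at 15 s |
| north-east | 0.0020 M | 1.20 equiv | 3.00 equiv (fed, over 15 s) | 2.50 equiv | 0.600 mM | 40 s | all else is in the flask from the start; the feed brings no volume worth counting |
| south-east | 0.0020 M | 1.20 equiv | 3.00 equiv | 2.50 equiv | 0.600 mM | 40 s | everything together at the start |
| north-west | 0.0020 M (fed, over 15 s) | 1.20 equiv | 3.00 equiv | 2.50 equiv | 0.600 mM | 40 s | all else is in the flask from the start; the feed brings no volume worth counting |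

    substrate + partner → intermediate A (k1 = 1280 M⁻¹ s⁻¹)
    second reagent + intermediate A → intermediate B (k2 = 11.6 M⁻¹ s⁻¹)
    third reagent + intermediate B → target (k3 = 15.4 M⁻¹ s⁻¹)
    substrate + second reagent → side product (k4 = 213 M⁻¹ s⁻¹)
    intermediate B + capture agent → trapped intermediate (k5 = 18.9 M⁻¹ s⁻¹)

- which flask leads in amount of target, in percent of the substrate charged ("all alike" within 1.5 percentage points) (south-west / north-east / south-east / north-west / all alike)
- how much target is there at the end, in percent of the substrate charged: south-west
- how much target is there at the end, in percent of the substrate charged: north-east
- how much target is there at the end, in percent of the substrate charged: south-east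
- how much target is there at the end, in percent of the substrate charged: north-west

I read the recipes row by row, asking of each how much second reagent the substrate meets. Both steps that use substrate carry c(substrate) as a factor, so it cancels when I divide one rate by the other. What remains, beside c(partner) over c(second reagent), is the selectivity factor, the constant of the partner step over that of the side step, S = 6.01. Integrated, c(partner) over its charge equals c(second reagent) over its charge, raised to the power S. The clock does not appear in that law, provided both stand there from the start and step two takes little. In south-east it should take little, since at the charged concentrations the half-life of intermediate A by step two, 10 s, is longer than that of substrate by step one, 0.23 s.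

South-east: at the start partner takes 70.6 % of what reacts, which suggests side product 29.4 %. The law then has partner using 55.4 % of the substrate charge, which implies side product 44.6 %. Their mean, 37.0 %, implies 34.4 %, so I take 35.7 %.

North-west has the same charges under the same law, so I expect the same split, with target later since the substrate arrives over 15 s, longer than the south-east half-life of substrate by step one.

South-west: the first portion is 1.00 equiv of second reagent and the next follows after 7.50 s, longer than the south-east half-life of substrate by step one, so I let the substrate meet partner and the first portion, and the start share suggests side product 12.2 %. I try 18.3 %, which implies 15.7 %, and I take the mean, 17.0 %.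

North-east: the feed breaks the law, but in one south-east half-life of substrate by step one it brings 0.0451 equiv of second reagent, a smaller dose than one south-west portion, so I expect less side product than in south-west. My reckoning stops at this split, and I give no target figure of my own. My order is north-east, south-west, south-east, north-west.

The forecast has the same order: north-east leads with 50 %, then south-west 44.5 %, south-east 40 %, north-west 35 %, from “starving the second reagent”.

The flasks give north-east first with 52.7 %, then south-west 44.9 %, south-east 40.4 %, north-west 35.4 %.

At 40.0 s side product stands at 35.8 % in south-east and 35.2 % in north-west, beside my 35.7 %, and at 17.5 % in south-west, beside my 17.0 %. The law with S = 6.01 uses each concentration only as a fraction of its charge, so for a neighbour of north-west charged with 5.0 × 10⁻⁴ M of substrate at the same equivalents I again expect 35.7 %, and that neighbour holds side product 35.6 %, with target 5.87 % and intermediate A 40.5 %.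

Its constants are invented, and the outcome is calculated.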